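## Retrosynthetic overview

- The target is released by base methanolysis of a hexa-acetate mono-camphanate. The camphanate, from (1S)-camphanic chloride (made from natural camphor), allows the correct enantiomer of the racemic cycloadduct to be isolated as one diastereomer.
- The cyclohexene is the only ring made, and all three stereocentres arise in one endo [4+2] cycloaddition. The dienophile is a 2'-hydroxychalcone (isobavachalcone 4,4'-diacetate) and the diene is an (E)-aryl diene (dehydroprenyl chalcone tetraacetate).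
- The dienophile comes from Claisen–Schmidt condensation of 3-prenyl-2,4-dihydroxyacetophenone with 4-hydroxybenzaldehyde; the prenyl group is put on by C-alkylation.
- The diene comes from Heck coupling and dehydration on an iodochalcone, itself from a BF3-mediated aldol condensation of acetylated 3-iodo-2,4-dihydroxyacetophenone with 2,4-diacetoxybenzaldehyde.
- All four arenes are bought; the cyclohexene is formed in step 10.

Assumption: the cyclohexene is numbered C1''(methyl)=C2''–C3''–C4''–C5''–C6''; the given SMILES then reads (3''S,4''R,5''S), with the C3''-aryl cis to the C4''-aroyl group and the C4''-aroyl trans to the C5''-aryl group.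

## Route

Step 1
Reactants: 1 2,4-dihydroxyacetophenone; 2 prenyl bromide (1-bromo-3-methylbut-2-ene)
Product: 3 1-[2,4-dihydroxy-3-(3-methylbut-2-en-1-yl)phenyl]ethanone
Conditions: KOH (10% aq.), 0 °C → rt; SiO2 chromatography
Reagents that add atoms: none
Why: C-alkylation of the ambident resorcinolate is fastest at C3, the carbon flanked by both oxygens, so the 3-prenyl ketone is obtained in modest yield after removal of O-prenyl and 5-prenyl by-products.

Step 2
Reactants: 3 1-[2,4-dihydroxy-3-(3-methylbut-2-en-1-yl)phenyl]ethanone; 4 4-hydroxybenzaldehyde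
Product: 6 isobavachalcone [(E)-1-[2,4-dihydroxy-3-(3-methylbut-2-en-1-yl)phenyl]-3-(4-hydroxyphenyl)prop-2-en-1-one], via β-hydroxy ketone 5 (not isolated)
Conditions: KOH (50% aq.), EtOH, rt → 40 °C, 48 h; then cold dil. AcOH to pH 5
Reagents that add atoms: none
Why: Claisen–Schmidt (aldol) condensation in which the methyl ketone enolate adds to the aldehyde and E1cB loss of water gives the thermodynamically favoured E-enone; the prenyl group is inert to base.

Step 3
Reactants: 6 isobavachalcone
Product: 7 isobavachalcone 4,4'-diacetate (2'-OH free)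
Conditions: Ac2O (2.2 equiv), pyridine, CH2Cl2, 0 °C
Reagents that add atoms: acetic anhydride CC(=O)OC(C)=O
Why: Selective O-acylation, since the 2'-hydroxyl is hydrogen-bonded to the ketone and flanked by the prenyl group and therefore reacts far more slowly than the 4- and 4'-hydroxyls.

Step 4
Reactants: 1 2,4-dihydroxyacetophenone
Product: 8 1-(2,4-dihydroxy-3-iodophenyl)ethanone
Conditions: I2 (0.4 equiv), HIO3 (0.2 equiv), EtOH/H2O, rt
Reagents that add atoms: iodine [I][I]; iodic acid OI(=O)=O
Why: Electrophilic aromatic iodination goes to C3, the position activated by both hydroxyls, and iodic acid reoxidises iodide so that water is the only co-product.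

Step 5
Reactants: 8 1-(2,4-dihydroxy-3-iodophenyl)ethanone
Product: 9 4-acetyl-2-iodo-1,3-phenylene diacetate
Conditions: Ac2O (3 equiv), pyridine, DMAP (cat.), CH2Cl2, rt
Reagents that add atoms: acetic anhydride CC(=O)OC(C)=O
Why: DMAP-catalysed O-acylation is forcing enough to esterify the chelated 2-hydroxyl as well, giving a ketone with no free phenol next to the iodide.

Step 6
Reactants: 10 2,4-dihydroxybenzaldehyde
Product: 11 4-formyl-1,3-phenylene diacetate
Conditions: Ac2O (2.5 equiv), pyridine, CH2Cl2, 0 °C → rt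
Reagents that add atoms: acetic anhydride CC(=O)OC(C)=O
Why: Simple O-acylation; masking the ortho-hydroxyl prevents benzopyrylium formation in the acid-mediated condensation that follows.

Step 7
Reactants: 9 4-acetyl-2-iodo-1,3-phenylene diacetate; 11 4-formyl-1,3-phenylene diacetate
Product: 13 (E)-1-(2,4-diacetoxy-3-iodophenyl)-3-(2,4-diacetoxyphenyl)prop-2-en-1-one, via β-hydroxy ketone 12 (not isolated)
Conditions: BF3·OEt2 (1.5 equiv), 1,4-dioxane, rt; aq. NaHCO3 work-up
Reagents that add atoms: none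
Why: Lewis-acid-mediated Claisen–Schmidt condensation (boron enol adds to the BF3-activated aldehyde, then dehydration to the E-enone) runs without base, so the four aryl acetates survive.

Step 8
Reactants: 13 (E)-1-(2,4-diacetoxy-3-iodophenyl)-3-(2,4-diacetoxyphenyl)prop-2-en-1-one; 14 2-methylbut-3-en-2-ol
Product: 15 (E)-1-[2,4-diacetoxy-3-[(E)-3-hydroxy-3-methylbut-1-en-1-yl]phenyl]-3-(2,4-diacetoxyphenyl)prop-2-en-1-one
Conditions: Pd(OAc)2 (5 mol%), P(o-tolyl)3 (10 mol%), NaOAc, DMF, 80 °C
Reagents that add atoms: none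
Why: Heck reaction in which zerovalent palladium inserts into the C–I bond, adds across the terminal alkene and undergoes syn β-hydride elimination to the E-styrenyl carbinol; the tertiary alcohol has no carbinol hydrogen, so no ketone can form.

Step 9
Reactants: 15 (E)-1-[2,4-diacetoxy-3-[(E)-3-hydroxy-3-methylbut-1-en-1-yl]phenyl]-3-(2,4-diacetoxyphenyl)prop-2-en-1-one
Product: 17 (E)-1-[2,4-diacetoxy-3-[(E)-3-methylbuta-1,3-dien-1-yl]phenyl]-3-(2,4-diacetoxyphenyl)prop-2-en-1-one, via tertiary mesylate 16 (not isolated)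
Conditions: MsCl, Et3N (excess), CH2Cl2, 0 °C → rt
Reagents that add atoms: none
Why: Dehydration by sulfonylation and elimination, where the tertiary allylic mesylate ionises readily and can only lose a methyl proton, giving the conjugated E-diene while the acetates block cyclisation to a chromene.

Step 10
Reactants: 7 isobavachalcone 4,4'-diacetate; 17 (E)-1-[2,4-diacetoxy-3-[(E)-3-methylbuta-1,3-dien-1-yl]phenyl]-3-(2,4-diacetoxyphenyl)prop-2-en-1-one (1.5 equiv)
Product: 18 racemic (3''S,4''R,5''S) endo cycloadduct hexaacetate (2'-OH of the prenylated benzoyl ring free)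
Conditions: Ag nanoparticles on SiO2 (0.5 mol% Ag; from AgBF4, Bu4NBH4 and silica), ClCH2CH2Cl, 50 °C, 48 h; SiO2 chromatography to remove the exo isomer
Reagents that add atoms: none
Why: Diels–Alder cycloaddition in which the silver surface activates only the chelating 2'-hydroxychalcone. The E-enone fixes C4''-aroyl trans to C5''-aryl, and the endo transition state with the E-diene puts C3''-aryl cis to C4''-aroyl (endo:exo about 2:1 expected). The ortho/para orientation joins the aryl-bearing diene terminus to the α-carbon, and the product is racemic.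

Step 11
Reactants: 18 racemic endo cycloadduct hexaacetate; 19 (1S)-(−)-camphanic chloride [(1S,4R)-4,7,7-trimethyl-3-oxo-2-oxabicyclo[2.2.1]heptane-1-carbonyl chloride]
Product: 20 (3''S,4''R,5''S) cycloadduct hexaacetate 2'-O-(1S)-camphanate (single diastereomer)
Conditions: Et3N, DMAP, CH2Cl2, rt; separation of the two diastereomeric esters on SiO2 (or by crystallisation)
Reagents that add atoms: none
Why: DMAP-catalysed esterification of the only free phenol places the camphor-derived (1S,4R) centres next to C4'', so the two enantiomers of 18 become diastereomeric esters that can be separated; the (3''S,4''R,5''S) ester is identified by crystal-structure analysis against the known camphanoyl configuration.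

Step 12
Reactants: 20 (3''S,4''R,5''S) cycloadduct hexaacetate 2'-O-(1S)-camphanate
Product: 21 target compound CNP0218862.2
Conditions: K2CO3 (cat.), MeOH/THF, 0 °C → rt, under argon; AcOH to pH 6
Reagents that add atoms: none
Why: Base-catalysed transesterification (methanolysis) removes all seven aryl esters without touching a bond at any stereocentre, and it avoids acid, which would ketalise the cis-disposed phenol and ketone or cyclise the prenyl group.

## Compound list

1 | 2,4-dihydroxyacetophenone | CC(=O)c1ccc(O)cc1O | starting material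
2 | prenyl bromide (1-bromo-3-methylbut-2-ene) | CC(C)=CCBr | starting material
3 | 1-[2,4-dihydroxy-3-(3-methylbut-2-en-1-yl)phenyl]ethanone | CC(=O)c1ccc(O)c(CC=C(C)C)c1O | intermediate
4 | 4-hydroxybenzaldehyde | O=Cc1ccc(O)cc1 | starting material
5 | 1-[2,4-dihydroxy-3-(3-methylbut-2-en-1-yl)phenyl]-3-hydroxy-3-(4-hydroxyphenyl)propan-1-one (racemic aldol, not isolated) | CC(C)=CCc1c(O)ccc(C(=O)CC(O)c2ccc(O)cc2)c1O | intermediate
6 | isobavachalcone, (E)-1-[2,4-dihydroxy-3-(3-methylbut-2-en-1-yl)phenyl]-3-(4-hydroxyphenyl)prop-2-en-1-one | CC(C)=CCc1c(O)ccc(C(=O)/C=C/c2ccc(O)cc2)c1O | intermediate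
7 | isobavachalcone 4,4'-diacetate, (E)-1-[4-acetoxy-2-hydroxy-3-(3-methylbut-2-en-1-yl)phenyl]-3-(4-acetoxyphenyl)prop-2-en-1-one | CC(C)=CCc1c(OC(C)=O)ccc(C(=O)/C=C/c2ccc(OC(C)=O)cc2)c1O | intermediate
8 | 1-(2,4-dihydroxy-3-iodophenyl)ethanone | CC(=O)c1ccc(O)c(I)c1O | intermediate
9 | 4-acetyl-2-iodo-1,3-phenylene diacetate | CC(=O)Oc1ccc(C(C)=O)c(OC(C)=O)c1I | intermediate
10 | 2,4-dihydroxybenzaldehyde | O=Cc1ccc(O)cc1O | starting material
11 | 4-formyl-1,3-phenylene diacetate (2,4-diacetoxybenzaldehyde) | CC(=O)Oc1ccc(C=O)c(OC(C)=O)c1 | intermediate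
12 | 1-(2,4-diacetoxy-3-iodophenyl)-3-(2,4-diacetoxyphenyl)-3-hydroxypropan-1-one (racemic aldol, not isolated) | CC(=O)Oc1ccc(C(O)CC(=O)c2ccc(OC(C)=O)c(I)c2OC(C)=O)c(OC(C)=O)c1 | intermediate
13 | (E)-1-(2,4-diacetoxy-3-iodophenyl)-3-(2,4-diacetoxyphenyl)prop-2-en-1-one | CC(=O)Oc1ccc(/C=C/C(=O)c2ccc(OC(C)=O)c(I)c2OC(C)=O)c(OC(C)=O)c1 | intermediate
14 | 2-methylbut-3-en-2-ol | C=CC(C)(C)O | starting material
15 | (E)-1-[2,4-diacetoxy-3-[(E)-3-hydroxy-3-methylbut-1-en-1-yl]phenyl]-3-(2,4-diacetoxyphenyl)prop-2-en-1-one | CC(=O)Oc1ccc(/C=C/C(=O)c2ccc(OC(C)=O)c(/C=C/C(C)(C)O)c2OC(C)=O)c(OC(C)=O)c1 | intermediate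
16 | methanesulfonate of the tertiary alcohol of 15 (not isolated) | CC(=O)Oc1ccc(/C=C/C(=O)c2ccc(OC(C)=O)c(/C=C/C(C)(C)OS(C)(=O)=O)c2OC(C)=O)c(OC(C)=O)c1 | intermediate
17 | (E)-1-[2,4-diacetoxy-3-[(E)-3-methylbuta-1,3-dien-1-yl]phenyl]-3-(2,4-diacetoxyphenyl)prop-2-en-1-one | CC(=O)Oc1ccc(/C=C/C(=O)c2ccc(OC(C)=O)c(/C=C/C(C)=C)c2OC(C)=O)c(OC(C)=O)c1 | intermediate
18 | racemic endo cycloadduct hexaacetate: 1''-methylcyclohex-1''-ene carrying at C3'' 2,6-diacetoxy-3-[(E)-3-(2,4-diacetoxyphenyl)acryloyl]phenyl, at C4'' 4-acetoxy-2-hydroxy-3-prenylbenzoyl and at C5'' 4-acetoxyphenyl; C3''/C4'' cis, C4''/C5'' trans (racemate; the SMILES shows the 3''S,4''R,5''S enantiomer) | CC(C)=CCc1c(OC(C)=O)ccc(C(=O)[C@H]2[C@@H](c3c(OC(C)=O)ccc(C(=O)/C=C/c4ccc(OC(C)=O)cc4OC(C)=O)c3OC(C)=O)C=C(C)C[C@@H]2c2ccc(OC(C)=O)cc2)c1O | intermediate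
19 | (1S)-(−)-camphanic chloride, (1S,4R)-4,7,7-trimethyl-3-oxo-2-oxabicyclo[2.2.1]heptane-1-carbonyl chloride | O=C(Cl)[C@@]12CC[C@@](C)(C(=O)O1)C2(C)C | starting material
20 | (3''S,4''R,5''S) cycloadduct hexaacetate whose 2'-oxygen on the prenylated benzoyl ring carries the (1S,4R)-camphanoyl group | CC(C)=CCc1c(OC(C)=O)ccc(C(=O)[C@H]2[C@@H](c3c(OC(C)=O)ccc(C(=O)/C=C/c4ccc(OC(C)=O)cc4OC(C)=O)c3OC(C)=O)C=C(C)C[C@@H]2c2ccc(OC(C)=O)cc2)c1OC(=O)[C@@]56CC[C@@](C)(C(=O)O5)C6(C)C | intermediate
21 | target: (3''S,4''R,5''S) cyclohexene carrying at C3'' 2,6-dihydroxy-3-[(E)-3-(2,4-dihydroxyphenyl)acryloyl]phenyl, at C4'' 2,4-dihydroxy-3-prenylbenzoyl and at C5'' 4-hydroxyphenyl; methyl on C1'' | CC(C)=CCc1c(O)ccc(C(=O)[C@H]2[C@@H](c3c(O)ccc(C(=O)/C=C/c4ccc(O)cc4O)c3O)C=C(C)C[C@@H]2c2ccc(O)cc2)c1O | target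

## Step count and risks

Total step count: 12.
Longest linear sequence: 8 steps (1 → 8 → 9 → 13 → 15 → 17 → 18 → 20 → 21).

Three steps most likely to fail:

**Step 7.** The BF3-mediated condensation may be spoiled by O→C acetyl transfer in the ortho-acetoxy ketone or by loss of an acetate. The fallback is a base-mediated condensation on acetal-protected phenols followed by protecting-group exchange; it sets out from 8 and 10 and comes back at 13. Ketone 8 is protected at O4 (MOMCl, K2CO3, acetone) to give 1-[2-hydroxy-3-iodo-4-(methoxymethoxy)phenyl]ethanone F1. Aldehyde 10 is converted (MOMCl, iPr2NEt, CH2Cl2) into 2,4-bis(methoxymethoxy)benzaldehyde F2. KOH/EtOH Claisen–Schmidt condensation of the two gives (E)-1-[2-hydroxy-3-iodo-4-(methoxymethoxy)phenyl]-3-[2,4-bis(methoxymethoxy)phenyl]prop-2-en-1-one F3. HCl/MeOH, harmless here because no prenyl or diene unit is present yet, gives (E)-1-(2,4-dihydroxy-3-iodophenyl)-3-(2,4-dihydroxyphenyl)prop-2-en-1-one F4, and Ac2O/pyridine/DMAP returns 13.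

**Step 10.** The cycloaddition may be slow with the hindered, acetoxy-flanked diene, or give poor endo selectivity. The fallback replaces surface catalysis by a stoichiometric boron template; it sets out from 7 (together with 17) and comes back at 18. Treatment of 7 with BH3·THF and biphenyl-2,2'-diol in THF gives the spiroborate chelate of 7 with biphenyl-2,2'-diolate F5, in which boron binds the 2'-phenolate and carbonyl oxygens and lowers the enone LUMO. This adds 17 at rt to 40 °C to give the spiroborate of the racemic endo cycloadduct F6, and MeOH/aq. NaHCO3 hydrolysis of the boron chelate releases 18.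

**Step 11.** Acylation of the hindered, chelated phenol with the bulky acid chloride may be sluggish, or the two diastereomers may not separate. The fallback is direct separation of enantiomers without covalent derivatisation; it sets out from 18 and comes back at 21. Preparative HPLC of racemic 18 on a cellulose tris(3,5-dimethylphenylcarbamate) phase gives the (3''S,4''R,5''S) enantiomer of hexaacetate 18 F7, assigned by circular dichroism. The K2CO3/MeOH conditions of step 12 then convert it directly into 21.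

Further compounds
F1 | step 7 | 1-[2-hydroxy-3-iodo-4-(methoxymethoxy)phenyl]ethanone | CC(=O)c1ccc(OCOC)c(I)c1O
F2 | step 7 | 2,4-bis(methoxymethoxy)benzaldehyde | COCOc1ccc(C=O)c(OCOC)c1
F3 | step 7 | (E)-1-[2-hydroxy-3-iodo-4-(methoxymethoxy)phenyl]-3-[2,4-bis(methoxymethoxy)phenyl]prop-2-en-1-one | COCOc1ccc(/C=C/C(=O)c2ccc(OCOC)c(I)c2O)c(OCOC)c1
F4 | step 7 | (E)-1-(2,4-dihydroxy-3-iodophenyl)-3-(2,4-dihydroxyphenyl)prop-2-en-1-one | Oc1ccc(/C=C/C(=O)c2ccc(O)c(I)c2O)c(O)c1
F5 | step 10 | spiroborate chelate of 7 with biphenyl-2,2'-diolate (boron bound to the 2'-phenolate oxygen, the carbonyl oxygen and both biphenolate oxygens) | CC(C)=CCc1c(OC(C)=O)ccc2c1O[B-]1(Oc3ccccc3-c3ccccc3O1)[O+]=C2/C=C/c1ccc(OC(C)=O)cc1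
F6 | step 10 | spiroborate of the racemic endo cycloadduct (boron chelate of 18 with biphenyl-2,2'-diolate; the 3''S,4''R,5''S enantiomer is drawn) | CC(C)=CCc1c(OC(C)=O)ccc2c1O[B-]1(Oc3ccccc3-c3ccccc3O1)[O+]=C2[C@H]1[C@@H](c3c(OC(C)=O)ccc(C(=O)/C=C/c4ccc(OC(C)=O)cc4OC(C)=O)c3OC(C)=O)C=C(C)C[C@@H]1c1ccc(OC(C)=O)cc1
F7 | step 11 | (3''S,4''R,5''S) enantiomer of hexaacetate 18 | CC(C)=CCc1c(OC(C)=O)ccc(C(=O)[C@H]2[C@@H](c3c(OC(C)=O)ccc(C(=O)/C=C/c4ccc(OC(C)=O)cc4OC(C)=O)c3OC(C)=O)C=C(C)C[C@@H]2c2ccc(OC(C)=O)cc2)c1O
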